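## The problem

Target 22 is an achiral, fully enolised trimer. A central 1-butanoyl-2,4,6-trihydroxybenzene carries a CH2 group at C3 and at C5. Each CH2 leads to an outer six-membered ring ("wing"), an enolised 6,6-dimethylcyclohexane-1,3,5-trione (filicinic acid ring) bonded to the bridge at C2' and acylated at C4', by acetyl in one wing and propanoyl in the other. There is no stereocentre, so the task is purely constitutional: two quaternary CMe2 carbons, twelve oxygen functions in fixed positions, a hexasubstituted central ring, and two wings that differ by one CH2 far from any group that could tell them apart. The finished molecule is delicate. The free phloroglucinol and β-triketone units are acidic, chelating and easily oxidised in base. The aryl–CH2–wing bonds can be cleaved and scrambled when strong acid protonates the arene at a bridge-bearing carbon, or when a free phenoxide expels a wing enolate. What makes a short route possible is the make-up of each wing: the neighbouring atoms C2' (bridge-bearing) and C3' (oxygen-bearing) are the two carbons of an ynol ether, and the chain C1'(=O)–C6'Me2–C5'(O)=C4'H is the skeleton of a 3-alkoxy-4,4-dimethylcyclobutenone. Because C6' is quaternary, a cyclobutenone–alkyne annulation cannot end in a phenol and must stop at a 6,6-dimethylcyclohexa-2,4-dienone, which is a filicinic ring with two oxygens held as enol ethers.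

## Retrosynthesis

**Phenols last (22 ⇒ 21).** The three aryl O–CH3 bonds of tri-O-methyl ether 21 are cut. Methyl is chosen because it survives the acidic bromomethylation, the organozinc coupling, the thermolysis and the acylations; benzyl or acetal groups would leave more gently but would not survive the HBr of step 2. Keeping the central ring capped until the end also shuts off phenoxide-driven bridge scission in every earlier step. The forward reaction must cleave one hindered and two chelated aryl ethers without breaking the aryl–CH2 bonds.

**Wing acyl groups (21 ⇒ 19 ⇒ 17).** The C4'–C(=O) bond of the propanoyl wing is cut first, then that of the acetyl wing, which leads to the symmetrical bis(filicinic) trimer 17. Cutting here and not at the bridges keeps the carbon frame of all three rings intact and turns the wing difference into two C-acylations of a cyclic 1,3-dione, a reaction with a strong thermodynamic preference for carbon. The two wings of 17 are equivalent and do not communicate, so the first acylation can only be statistical. It is therefore run with a deficiency of acid so that the main by-product is recoverable 17. Acylation must occur at C4' only and leave the aryl ketone and aryl ethers alone.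

**Enol ethers (17 ⇒ 16).** Four enol C–OEt bonds are reconnected. Bis(dienone) 16 is 17 with every wing oxygen except the C1' carbonyl masked, which is the form the annulation delivers directly. The forward step is a plain aqueous acid hydrolysis that must stop at the trione because C6' cannot aromatise.

**Both wing rings (16 ⇒ 8 + two 11).** In each wing the bonds C1'–C2' and C3'–C4' are cut. This gives the bis(ynol ether) 8 and two molecules of 3-ethoxy-4,4-dimethylcyclobutenone 11. The cut is preferred to the classical one at the bridges for three reasons:
- it removes both outer rings at once and leaves a precursor whose only ring is the arene;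
- it is bidirectional, so the second wing costs no extra step;
- it runs under neutral, reagent-free conditions and loses no atoms.

The forward cascade passes through vinylketene 12, alkenylcyclobutenone 13, dienylketene 14 and the mono-annulated compound 15. It needs regiocontrol in the ketene–ynol ether [2+2] event, and a temperature high enough to open 11 but too low for the ethyl ynol ether to fragment.

**Ynol ether arms (8 ⇒ 4 + 5).** The two benzylic CH2–C(sp) bonds are cut, giving dibromide 4 and ethoxyacetylene 5. Direct alkylation with lithium acetylide 6 is the textbook way, but 6 would add to or enolise the butanoyl ketone. Transmetalation to the zinc reagent 7 and palladium-catalysed coupling forms the same bonds while leaving the ketone alone, so no protecting group is needed.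

**Cyclobutenone (11 ⇒ 9 + 5).** The four-membered ring is opened to dimethylketene 10 and 5. Ketene 10 is made in the flask from isobutyryl chloride 9. The polarity of the two partners fixes the regiochemistry.

**Central unit (4 ⇒ 3 ⇒ 1 + 2).** The two aryl–CH2Br bonds and then the aryl–acyl bond are cut, giving 1,3,5-trimethoxybenzene 1 and butyryl chloride 2. Acylation comes first: it uses the symmetry of 1 and leaves exactly two equivalent free positions for the bromomethylation.

## Roads not taken

**Alternative 1: central ring by Effenberger-type annulation.**
- Cut: the central ring is formed last by cutting its C2–C3 and C5–C6 bonds.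
- Forward: the pentan-3-one A2, which carries a finished, O-methylated wing on each terminal carbon, is converted to its silyl enol ether A3. This is acylated at both α-carbons by malonyl dichloride A4 to give phloroglucinol A1. Butyrylation with 2 at the one free ring position and hydrolysis of four vinylogous methyl esters would finish the synthesis.
- Merits: the acetyl and propanoyl wings are fixed by construction, with no statistical step. The last deprotection is a mild vinylogous ester hydrolysis, not an aryl ether cleavage. In both respects this road is better than the chosen one.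
- Weak points: acyclic silyl enol ethers and A4 tend to stop at 4-hydroxy-2-pyranones (C,O- instead of C,C-diacylation). The reaction liberates HCl next to four acid-labile vinylogous esters. A2 needs two different wings made separately and joined to a three-carbon linchpin, a long linear prelude.
- Comparison: the chosen plan sets against the better wing control a ring-forming step of predictable pericyclic reactivity and a four-step access to its precursor.

**Alternative 2: both wings by pyranone-to-carbocycle transformation.**
- Cut: in each wing the bond between the acyl-bearing carbon and the C(=O) next to CMe2.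
- Forward: hydroxide adds to C6 of each 4-pyranone of the bis(pyranone) diester A6. The rings open to triketone anions, and the methylene between the two new carbonyls attacks the CMe2-bound ester (Claisen-type closure). The product is A5, which is the same compound as 21.
- Merits: the acyl groups are part of the skeleton from the outset, so no late C-acylation is needed, and the road joins the chosen one at its penultimate compound.
- Weak points: A6 has a 3-benzylated, 2-tert-alkylated pyranone on each side, which cannot be made by simple alkylation of a pyranone and would have to be built ring by ring. The hindered ester may be saponified instead of attacked. Attaching two different pyranones to a symmetrical central unit raises the same statistical problem one stage earlier.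
- Comparison: it ends with the same demethylation, so it offers no gain at the most delicate step and costs more steps before it.

**Alternative 3: butanoyl group and C2 oxygen by aryne insertion.**
- Cut: the C1–C(=O) and C2–O bonds of the central ring, at the very end.
- Forward: fluoride converts silyl triflate A8 to aryne A9. Butanoic acid A10 adds through oxygen at C2 (the aryne carbon remote from the flanking methoxy group), and the C1 aryl anion takes the acyl group to give hydroxy ketone A7.
- Merits: two adjacent substituents are set in one neutral step with regiochemistry directed by the methoxy group. The ketone never meets organometallic reagents, which is an advantage over the chosen plan, where a zinc reagent is needed for that reason.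
- Weak points: A8 is a hexasubstituted arene with two different wings, so all the hard problems (wing construction, wing differentiation, bridge formation) are unsolved before the key step. Simple O-arylation of A10 competes with acyl transfer. The aryne sits next to benzylic CH2 groups and enolisable wings that can protonate it or react with it. A7 still needs two aryl ethers and four vinylogous esters cleaved.
- Comparison: the key step is spent on the bond that the chosen plan makes in step 1 by a routine Friedel–Crafts acylation.

Key step: step 5

Assumption: the β-triketone/enol tautomers of the wing rings interconvert freely; each compound is drawn as one tautomer and is taken to be the same compound as any other tautomer, including the one in the target SMILES.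

## Route

Step 1
Reactants: 1 1,3,5-trimethoxybenzene; 2 butyryl chloride
Product: 3 1-(2,4,6-trimethoxyphenyl)butan-1-one
Conditions: Bi(OTf)3 (5 mol%), MeNO2, 50 °C
Reagents that add atoms: none
Why: Friedel–Crafts acylation of a strongly activated arene; the acyl group stops a second acylation, and the catalytic, non-chelating Lewis acid avoids the ortho-demethylation that stoichiometric AlCl3 can cause.

Step 2
Reactants: 3 1-(2,4,6-trimethoxyphenyl)butan-1-one
Product: 4 1-[3,5-bis(bromomethyl)-2,4,6-trimethoxyphenyl]butan-1-one
Conditions: (CH2O)n (3 equiv), HBr (33% in AcOH), AcOH, 40 °C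
Reagents that add atoms: paraformaldehyde (as formaldehyde), C=O; hydrogen bromide, Br
Why: Blanc-type bromomethylation at the only two free ring positions, each flanked by two methoxy groups; the ketone is twisted out of conjugation by its two ortho substituents and deactivates little, and moderate temperature limits diarylmethane formation and ether cleavage.

Step 3
Reactants: 4 1-[3,5-bis(bromomethyl)-2,4,6-trimethoxyphenyl]butan-1-one; 5 ethoxyacetylene
Product: 8 1-[3,5-bis(3-ethoxyprop-2-yn-1-yl)-2,4,6-trimethoxyphenyl]butan-1-one, via lithium ethoxyacetylide 6 (not isolated), via ethoxyethynylzinc chloride 7 (not isolated)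
Conditions: 5 (2.6 equiv), n-BuLi, THF, −78 °C; ZnCl2, −78 → 0 °C; then 4, PdCl2(DPEphos) (5 mol%; DPEphos = bis[2-(diphenylphosphino)phenyl] ether), THF, 23 °C; pH 7 buffer work-up
Reagents that add atoms: none
Why: Negishi coupling of a benzylic bromide with an alkynylzinc: zerovalent palladium inserts into the benzylic C–Br bond, and transmetalation and reductive elimination form the sp3–sp bond; the zinc acetylide 7 is too weakly basic and nucleophilic to attack the hindered, enolisable aryl ketone that lithium acetylide 6 would not spare.

Step 4
Reactants: 9 isobutyryl chloride; 5 ethoxyacetylene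
Product: 11 3-ethoxy-4,4-dimethylcyclobut-2-en-1-one, via dimethylketene 10 (not isolated)
Conditions: Et3N (1.2 equiv), Et2O, 0 → 35 °C
Reagents that add atoms: none
Why: Dehydrochlorination gives ketene 10, which is trapped in a thermal ketene–alkyne [2+2] cycloaddition; the ketene carbonyl carbon bonds to the nucleophilic terminal CH of the ynol ether, so OEt ends at C3 next to CMe2.

Step 5
Reactants: 8 1-[3,5-bis(3-ethoxyprop-2-yn-1-yl)-2,4,6-trimethoxyphenyl]butan-1-one; 11 3-ethoxy-4,4-dimethylcyclobut-2-en-1-one (two equivalents react)
Product: 16 2,2'-[(5-butanoyl-2,4,6-trimethoxy-1,3-phenylene)bis(methylene)]bis(3,5-diethoxy-6,6-dimethylcyclohexa-2,4-dien-1-one), via vinylketene 12 (not isolated), via alkenylcyclobutenone 13 (not isolated), via dienylketene 14 (not isolated), via mono-dienone 15 (not isolated)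
Conditions: 11 (3 equiv), degassed toluene (0.1 M), 85 °C, sealed vessel; chromatography on Et3N-deactivated silica
Reagents that add atoms: none
Why: Thermal 4π-electrocyclic opening of 11 gives vinylketene 12, whose ketene C=C adds to one ynol ether of 8 in a [2+2] cycloaddition to give alkenylcyclobutenone 13; this reopens (4π) to dienylketene 14, which closes between the ketene carbon and the CMe2 terminus to give the first dienone ring (15), and the second arm repeats the same stages to give 16. The closest known reaction is the Danheiser annulation of cyclobutenones with alkoxyalkynes, in its variant with 4,4-disubstituted cyclobutenones, where the quaternary terminus blocks enolisation to a phenol and the cyclohexa-2,4-dienone is the end product. Both six-membered rings are closed by thermal disrotatory 6π-electrocyclisation, each re-forming the C(=O)–CMe2 bond that was broken when 11 opened. The only stereocentre on the path, the ring CH of 13, is racemic and is erased on ring opening; 16 has none. The step needs regiocontrol in the [2+2] event, and the polarity of the partners supplies it: the nucleophilic CH2-bearing alkyne carbon bonds to the electrophilic ketene carbonyl carbon, which places the bridge carbon next to C=O and the OEt carbon next to the ring CH. Chemoselectivity for the ynol ethers over the aryl ketone and over ketene self-reaction rests on the high ketenophilicity of alkoxyalkynes and on the excess of 11; the temperature is held below that at which ethyl ynol ethers fragment by a retro-ene path.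

Step 6
Reactants: 16 bis(diethoxydienone)
Product: 17 1-{3,5-bis[(2,4-dihydroxy-3,3-dimethyl-6-oxocyclohexa-1,4-dien-1-yl)methyl]-2,4,6-trimethoxyphenyl}butan-1-one (both wings free filicinic rings, C4'–H)
Conditions: 2 M aq. HCl, THF, 45 °C
Reagents that add atoms: water, O
Why: Acid hydrolysis of two dienol ethers and two vinylogous esters (C-protonation, hydration of the oxocarbenium ion, loss of ethanol); the quaternary C6' stops the sequence at the trione, and aryl methyl ethers and bridges are stable to dilute aqueous acid.

Step 7
Reactants: 17 bis(filicinic) trimer tri-O-methyl ether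
Product: 19 mono-acetyl compound (one wing 4'-acetylfilicinic, the other still C4'–H), via enol acetate 18 (not isolated)
Conditions: AcOH (0.7 equiv), DCC (0.7 equiv), DMAP (1.5 equiv), CH2Cl2, 0 → 23 °C; recovered 17 recycled
Reagents that add atoms: acetic acid, CC(=O)O
Why: Carbodiimide-mediated O-acylation of the enolised trione followed by DMAP-catalysed O-to-C acyl migration, the standard route to 2-acylcyclohexane-1,3-diones; C4' is the only enolisable ring carbon bearing hydrogen and the chelated β-triketone is the thermodynamic sink. The two wings are equivalent, so a statistical mixture is expected, and the deficiency of acid shifts it toward 19 and recoverable 17.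

Step 8
Reactants: 19 mono-acetyl compound
Product: 21 tri-O-methyl ether of the target (acetyl wing, propanoyl wing, central ring as trimethyl ether), via enol propionate 20 (not isolated)
Conditions: EtCO2H (1.3 equiv), DCC (1.3 equiv), DMAP (1.5 equiv), CH2Cl2, 23 °C; MeOH quench
Reagents that add atoms: propanoic acid, CCC(=O)O
Why: The same O-acylation/DMAP-catalysed acyl migration on the one wing that still has a C4'–H; the acetylated wing has no free ring carbon, and any enol ester formed on it is cleaved by the methanol quench.

Step 9
Reactants: 21 tri-O-methyl ether of the target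
Product: 22 target: 1-butanoyl-2,4,6-trihydroxybenzene carrying at C3 the (4'-acetylfilicinic)methyl group and at C5 the (4'-propanoylfilicinic)methyl group
Conditions: BBr3 (8 equiv), CH2Cl2, −78 → 0 °C; MeOH, then 1 M aq. HCl
Reagents that add atoms: none
Why: Lewis-acid cleavage of aryl methyl ethers (O-coordination, attack of bromide on methyl); the two methoxy groups ortho to the ketone are activated by chelation, and the 4-OMe, twisted by two ortho CH2 groups, is basic and exposed. Low temperature is used because the aryl–CH2 bonds can cleave under strong acid.

## Compound list

1 | 1,3,5-trimethoxybenzene | COc1cc(OC)cc(OC)c1 | starting material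
2 | butyryl chloride | CCCC(Cl)=O | starting material
3 | 1-(2,4,6-trimethoxyphenyl)butan-1-one | CCCC(=O)c1c(OC)cc(OC)cc1OC | intermediate
4 | 1-[3,5-bis(bromomethyl)-2,4,6-trimethoxyphenyl]butan-1-one | CCCC(=O)c1c(OC)c(CBr)c(OC)c(CBr)c1OC | intermediate
5 | ethoxyacetylene | CCOC#C | starting material
6 | lithium ethoxyacetylide | [Li]C#COCC | intermediate (not isolated)
7 | ethoxyethynylzinc chloride | Cl[Zn]C#COCC | intermediate (not isolated)
8 | 1-[3,5-bis(3-ethoxyprop-2-yn-1-yl)-2,4,6-trimethoxyphenyl]butan-1-one | CCCC(=O)c1c(OC)c(CC#COCC)c(OC)c(CC#COCC)c1OC | intermediate
9 | isobutyryl chloride | CC(C)C(Cl)=O | starting material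
10 | dimethylketene | CC(C)=C=O | intermediate (not isolated)
11 | 3-ethoxy-4,4-dimethylcyclobut-2-en-1-one | CCOC1=CC(=O)C1(C)C | intermediate
12 | 3-ethoxy-4-methylpenta-1,3-dien-1-one (vinylketene from 11) | CC(C)=C(OCC)C=C=O | intermediate (not isolated)
13 | first-arm [2+2] adduct: 2-(arylmethyl)-3-ethoxy-4-(1-ethoxy-2-methylprop-1-enyl)cyclobut-2-en-1-one, second arm still the ynol ether; racemic | CCCC(=O)c1c(OC)c(CC#COCC)c(OC)c(CC2=C(OCC)C(C(OCC)=C(C)C)C2=O)c1OC | intermediate (not isolated)
14 | first-arm dienylketene: aryl-CH2–C(=C=O)–C(OEt)=CH–C(OEt)=CMe2, ketene and alkenyl cis on the central C=C | CCCC(=O)c1c(OC)c(CC#COCC)c(OC)c(CC(=C=O)/C(OCC)=C\C(OCC)=C(C)C)c1OC | intermediate (not isolated)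
15 | mono-annulated compound: one 3,5-diethoxy-6,6-dimethylcyclohexa-2,4-dienone wing, one 3-ethoxyprop-2-ynyl arm | CCCC(=O)c1c(OC)c(CC#COCC)c(OC)c(CC2=C(OCC)C=C(OCC)C(C)(C)C2=O)c1OC | intermediate (not isolated)
16 | 2,2'-[(5-butanoyl-2,4,6-trimethoxy-1,3-phenylene)bis(methylene)]bis(3,5-diethoxy-6,6-dimethylcyclohexa-2,4-dien-1-one) | CCCC(=O)c1c(OC)c(CC2=C(OCC)C=C(OCC)C(C)(C)C2=O)c(OC)c(CC2=C(OCC)C=C(OCC)C(C)(C)C2=O)c1OC | intermediate
17 | 1-{3,5-bis[(2,4-dihydroxy-3,3-dimethyl-6-oxocyclohexa-1,4-dien-1-yl)methyl]-2,4,6-trimethoxyphenyl}butan-1-one | CCCC(=O)c1c(OC)c(CC2=C(O)C=C(O)C(C)(C)C2=O)c(OC)c(CC2=C(O)C=C(O)C(C)(C)C2=O)c1OC | intermediate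
18 | enol acetate of 17 (one wing O-acetylated at the C5' oxygen; one regioisomer shown) | CCCC(=O)c1c(OC)c(CC2=C(O)C=C(OC(C)=O)C(C)(C)C2=O)c(OC)c(CC2=C(O)C=C(O)C(C)(C)C2=O)c1OC | intermediate (not isolated)
19 | mono-acetyl compound: one 4'-acetylfilicinic wing, one unacylated filicinic wing, central ring trimethyl ether | CCCC(=O)c1c(OC)c(CC2=C(O)C(C)(C)C(=O)C(C(C)=O)=C2O)c(OC)c(CC2=C(O)C=C(O)C(C)(C)C2=O)c1OC | intermediate
20 | enol propionate of 19 (free wing O-propanoylated at the C5' oxygen; one regioisomer shown) | CCCC(=O)c1c(OC)c(CC2=C(O)C(C)(C)C(=O)C(C(C)=O)=C2O)c(OC)c(CC2=C(O)C=C(OC(=O)CC)C(C)(C)C2=O)c1OC | intermediate (not isolated)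
21 | tri-O-methyl ether of the target | CCCC(=O)c1c(OC)c(CC2=C(O)C(C)(C)C(=O)C(C(C)=O)=C2O)c(OC)c(CC2=C(O)C(C)(C)C(=O)C(C(=O)CC)=C2O)c1OC | intermediate
22 | target (CNP0325527.0) | CCCC(=O)c1c(O)c(CC2=C(O)C(C)(C)C(=O)C(C(C)=O)=C2O)c(O)c(CC2=C(O)C(C)(C)C(=O)C(C(=O)CC)=C2O)c1O | target

## Step count and risks

Total: 9 steps. Longest linear sequence: 8 steps (steps 1, 2, 3, 5, 6, 7, 8, 9); step 4 is a one-step side branch.

**Step 5 (key step).**
- What may go wrong: the donor-stabilised cyclobutenone 11 may open only slowly. Vinylketene 12 can be lost by a [1,5]-hydrogen shift from the methyl group cis to the ketene, or by self-reaction. If the temperature has to be raised, the ethyl ynol ether arms of 8 may fragment by the retro-ene path before they are trapped. The second arm may also lag behind the first.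
- Fallback: give up the pericyclic wing construction and attach preformed wings. Filicinic acid F1 is made in one known step by geminal C-methylation of phloroglucinol (Oc1cc(O)cc(O)c1) with iodomethane (CI) and NaOMe in MeOH. Dibromide 4 is then used to C-benzylate F1 twice, with F1 in large excess in aqueous KOH at 0 °C so that each filicinate reacts only once. This gives 17 directly, and the route resumes at step 7.

**Step 3.**
- What may go wrong: homocoupling or reduction of the electron-rich benzylic bromide at palladium, slow transmetalation of the zinc acetylide, and acid-catalysed hydration of the ynol ether arms during work-up.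
- Fallback: mask the ketone and use the hard acetylide in a plain substitution. Dibromide 4 is converted with TBSOTf and iPr2NEt in CH2Cl2 to the silyl enol ether of its butanoyl group, F2 (enol ether geometry is inconsequential). Alkylation of lithium ethoxyacetylide 6 with F2 in THF/DMPU gives the bis(ynol ether) silyl enol ether F3. Buffered fluoride (Bu4NF, AcOH, THF, 0 °C) returns the ketone and delivers 8.

**Step 7.**
- What may go wrong: the O-to-C acyl migration may stall at enol ester mixtures. Over-acylation to the bis-acetyl compound, and co-elution of three acidic, chelating compounds, would erode the statistical step further.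
- Fallback: direct electrophilic C-acylation that stops at a neutral chelate. 17 is treated with a deficiency of acetic anhydride in BF3·OEt2/CH2Cl2; the acetylated wing is held as its difluoroboron chelate F4, which is non-acidic and separates readily from unreacted 17. Warm aqueous NaOAc in EtOH hydrolyses F4 to 19.

**Step 9.**
- What may go wrong: acid-induced scission and scrambling of the aryl–CH2–wing bonds (retro-Friedel–Crafts), incomplete cleavage of the hindered 4-methoxy group, and boron chelates of the β-triketones that resist hydrolysis.
- Fallback: move the Lewis-acid step ahead of the acylations, where less material is at stake and the wings carry no chelating acyl groups. 17 is demethylated with BBr3 (CH2Cl2, −78 → 0 °C) to the triphenol F5. F5 is acetylated under the conditions of step 7 to the mono-acetyl triphenol F6, and F6 is propanoylated under the conditions of step 8 to give 22. Phenolic esters formed on the way are carried to carbon by the DMAP-catalysed acyl transfer or removed by brief methanolysis.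

## Further compounds

F1 | step 5 | filicinic acid (6,6-dimethylcyclohexane-1,3,5-trione) | CC1(C)C(=O)CC(=O)CC1=O
F2 | step 3 | tert-butyldimethylsilyl enol ether of 4: (Z)-1-[3,5-bis(bromomethyl)-2,4,6-trimethoxyphenyl]-1-(tert-butyldimethylsilyloxy)but-1-ene | CC/C=C(\O[Si](C)(C)C(C)(C)C)c1c(OC)c(CBr)c(OC)c(CBr)c1OC
F3 | step 3 | tert-butyldimethylsilyl enol ether of 8: (Z)-1-[3,5-bis(3-ethoxyprop-2-yn-1-yl)-2,4,6-trimethoxyphenyl]-1-(tert-butyldimethylsilyloxy)but-1-ene | CC/C=C(\O[Si](C)(C)C(C)(C)C)c1c(OC)c(CC#COCC)c(OC)c(CC#COCC)c1OC
F4 | step 7 | difluoroboron chelate of 19 (BF2 bridging the acetyl oxygen and the C3' oxygen of the acetylated wing) | CCCC(=O)c1c(OC)c(CC2=C(O)C(C)(C)C(=O)C3=C2O[B-](F)(F)[O+]=C3C)c(OC)c(CC2=C(O)C=C(O)C(C)(C)C2=O)c1OC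
F5 | step 9 | 1-{3,5-bis[(2,4-dihydroxy-3,3-dimethyl-6-oxocyclohexa-1,4-dien-1-yl)methyl]-2,4,6-trihydroxyphenyl}butan-1-one (triphenol, both wings unacylated) | CCCC(=O)c1c(O)c(CC2=C(O)C=C(O)C(C)(C)C2=O)c(O)c(CC2=C(O)C=C(O)C(C)(C)C2=O)c1O
F6 | step 9 | mono-acetyl triphenol (one 4'-acetylfilicinic wing, one unacylated wing, free central phenols) | CCCC(=O)c1c(O)c(CC2=C(O)C(C)(C)C(=O)C(C(C)=O)=C2O)c(O)c(CC2=C(O)C=C(O)C(C)(C)C2=O)c1O
A1 | alternative 1 | 2,4-bis(wing-methyl)phloroglucinol, wings as 3',5'-di-O-methyl acetyl- and propanoylfilicinic rings, ring C–H free between two OH | Oc1cc(O)c(CC2=C(OC)C(C)(C)C(=O)C(C(=O)CC)=C2OC)c(O)c1CC1=C(OC)C(C)(C)C(=O)C(C(C)=O)=C1OC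
A2 | alternative 1 | 1,5-bis(wing)pentan-3-one (one O-methylated acetyl wing, one O-methylated propanoyl wing) | O=C(CCC1=C(OC)C(C)(C)C(=O)C(C(C)=O)=C1OC)CCC1=C(OC)C(C)(C)C(=O)C(C(=O)CC)=C1OC
A3 | alternative 1 | trimethylsilyl enol ether of A2 (Z, one regioisomer shown) | C[Si](C)(C)O/C(CCC1=C(OC)C(C)(C)C(=O)C(C(=O)CC)=C1OC)=C\CC1=C(OC)C(C)(C)C(=O)C(C(C)=O)=C1OC
A4 | alternative 1 | malonyl dichloride | O=C(Cl)CC(Cl)=O
A5 | alternative 2 | tri-O-methyl ether of the target (identical with 21) | CCCC(=O)c1c(OC)c(CC2=C(O)C(C)(C)C(=O)C(C(C)=O)=C2O)c(OC)c(CC2=C(O)C(C)(C)C(=O)C(C(=O)CC)=C2O)c1OC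
A6 | alternative 2 | bis(4-pyranone) diester: central trimethoxybutyrophenone with a 6-methyl- and a 6-ethyl-4-pyranon-3-ylmethyl group, each pyranone bearing C(CH3)2CO2CH3 at C2 | CCCC(=O)c1c(OC)c(Cc2c(C(C)(C)C(=O)OC)oc(C)cc2=O)c(OC)c(Cc2c(C(C)(C)C(=O)OC)oc(CC)cc2=O)c1OC
A7 | alternative 3 | 4,6-di-O-methyl ether of the target with both wings as 3',5'-di-O-methyl ethers (free C2–OH, C1 butanoyl) | CCCC(=O)c1c(O)c(CC2=C(OC)C(C)(C)C(=O)C(C(C)=O)=C2OC)c(OC)c(CC2=C(OC)C(C)(C)C(=O)C(C(=O)CC)=C2OC)c1OC
A8 | alternative 3 | aryne precursor: C1 trimethylsilyl, C2 trifluoromethanesulfonate, C3/C5 masked wing-methyl groups, C4/C6 methoxy | C[Si](C)(C)c1c(OS(=O)(=O)C(F)(F)F)c(CC2=C(OC)C(C)(C)C(=O)C(C(C)=O)=C2OC)c(OC)c(CC2=C(OC)C(C)(C)C(=O)C(C(=O)CC)=C2OC)c1OC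
A9 | alternative 3 | C1–C2 aryne from A8 | COC1=C(CC2=C(OC)C(C)(C)C(=O)C(C(=O)CC)=C2OC)C(OC)=C(CC2=C(OC)C(C)(C)C(=O)C(C(C)=O)=C2OC)C#C1
A10 | alternative 3 | butanoic acid | CCCC(=O)O
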